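**Plan**
1. Retrosynthetic cuts: the C8–C(benzylic) bond together with a temporary O1–acyl (lactone) bond; then O1–C2 of the chromanone; then C6–prenyl, traced back to an O5 1,1-dimethylallyl ether; then the aryl–C4 (ketone) bond; then C3–CH3.
2. Enabling feature: C8 is ortho to the ring oxygen O1, and the carboxyl carbon is 1,5 to O1 through C8 and the benzylic carbon. The side chain is therefore a ring-opened 4-phenyl-3,4-dihydrocoumarin whose lactone oxygen is O1, so the phenol that later becomes O1 can deliver a cinnamoyl unit to C8.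
3. Forward order: chiral-pool acyl chain plus lithiated 5-methoxyresorcinol give a 2,6-dihydroxy-4-methoxyaryl ketone with two equivalent hydroxyls; mono 1,1-dimethylallyl ether; carbene-catalysed annulation with phenylpropynal (dihydrocoumarin ring first); lactone opened and chromanone ring closed on the released phenol; Claisen shift gives 5-OH and 6-prenyl; free acid.
4. Stereochemistry: C3 from Fráter–Seebach anti-methylation of methyl (R)-3-hydroxybutanoate; C2 by Mitsunobu inversion of the (R)-carbinol (anti aldol gives the cis chromanone); the benzylic centre from the chiral triazolium catalyst.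
5. Regiochemistry is fixed by the equivalence of the two hydroxyls and by which oxygen is free at each stage.

Key step: step 8

Remark (catalyst sense): the enantiomer of the aminoindanol-derived N-mesityl triazolium salt that gives the (R) benzylic centre is fixed in a first screen.
Remark (reagent): tert-butyl 2-methylbut-3-en-2-yl carbonate is treated as a catalogue reagent.

Step 1
Reactants: 1 methyl (R)-3-hydroxybutanoate
Product: 3 methyl (2R,3R)-3-hydroxy-2-methylbutanoate, via dilithium alkoxide-enolate 2 (not isolated)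
Conditions: LDA (2.2 equiv), THF, −78 to −20 °C; MeI, DMPU, −78 to 0 °C; aq. NH4Cl
Reagents that add atoms: iodomethane, CI
Why: Fráter–Seebach alkylation, in which the chelated dianion is methylated on the face away from the C3 methyl group, so the anti (2R,3R) ester should be the main product and C2 is set by the existing C3 centre.

Step 2
Reactants: 3 methyl (2R,3R)-3-hydroxy-2-methylbutanoate
Product: 4 methyl (2R,3R)-3-[(tert-butyldimethylsilyl)oxy]-2-methylbutanoate
Conditions: TBSCl, imidazole, DMF, rt
Reagents that add atoms: tert-butyldimethylsilyl chloride, CC(C)(C)[Si](C)(C)Cl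
Why: Standard silylation of a secondary alcohol, which masks the hydroxyl for the organolithium, palladium and carbene steps without touching either stereocentre.

Step 3
Reactants: 4 methyl (2R,3R)-3-[(tert-butyldimethylsilyl)oxy]-2-methylbutanoate
Product: 5 (2R,3R)-3-[(tert-butyldimethylsilyl)oxy]-N-methoxy-N,2-dimethylbutanamide
Conditions: MeNHOMe·HCl, i-PrMgCl, THF, −20 to 0 °C
Reagents that add atoms: N,O-dimethylhydroxylamine hydrochloride, CNOC.Cl
Why: Weinreb amide formation by aminolysis of the ester with the magnesium amide, a weakly basic nucleophile that should not enolise the ester, so C2 is kept.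

Step 4
Reactants: 6 5-methoxybenzene-1,3-diol
Product: 7 1-methoxy-3,5-bis(methoxymethoxy)benzene
Conditions: MOMCl, i-Pr2NEt, CH2Cl2, 0 °C to rt
Reagents that add atoms: chloromethyl methyl ether, COCCl
Why: O-alkylation of both phenols to the MOM acetals, which protect them and serve as the directing groups for the metalation.

Step 5
Reactants: 7 1-methoxy-3,5-bis(methoxymethoxy)benzene; 5 (2R,3R)-3-[(tert-butyldimethylsilyl)oxy]-N-methoxy-N,2-dimethylbutanamide
Product: 9 (2R,3R)-3-[(tert-butyldimethylsilyl)oxy]-1-[4-methoxy-2,6-bis(methoxymethoxy)phenyl]-2-methylbutan-1-one, via aryllithium 8 (not isolated)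
Conditions: n-BuLi, THF, 0 °C; then 5, −78 to 0 °C; aq. NH4Cl
Reagents that add atoms: none
Why: Directed ortho-metalation at the carbon flanked by the two MOM ethers, then Weinreb ketone synthesis, which releases the ketone only on work-up, so no over-addition and no base-induced epimerisation of the α-centre is expected.

Step 6
Reactants: 9 (2R,3R)-3-[(tert-butyldimethylsilyl)oxy]-1-[4-methoxy-2,6-bis(methoxymethoxy)phenyl]-2-methylbutan-1-one
Product: 10 (2R,3R)-3-[(tert-butyldimethylsilyl)oxy]-1-(2,6-dihydroxy-4-methoxyphenyl)-2-methylbutan-1-one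
Conditions: ZnBr2, n-PrSH, CH2Cl2, 0 °C
Reagents that add atoms: none
Why: Lewis acid/thiol cleavage of aryl MOM acetals, in which the thiol traps the methoxymethyl cation; the short cold exposure should spare the hindered secondary TBS ether and the β-silyloxy ketone.

Step 7
Reactants: 10 (2R,3R)-3-[(tert-butyldimethylsilyl)oxy]-1-(2,6-dihydroxy-4-methoxyphenyl)-2-methylbutan-1-one
Product: 11 (2R,3R)-3-[(tert-butyldimethylsilyl)oxy]-1-{2-hydroxy-4-methoxy-6-[(2-methylbut-3-en-2-yl)oxy]phenyl}-2-methylbutan-1-one
Conditions: Pd(PPh3)4 (5 mol%), tert-butyl 2-methylbut-3-en-2-yl carbonate (1.2 equiv), THF, 0 °C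
Reagents that add atoms: tert-butyl 2-methylbut-3-en-2-yl carbonate, CC(C)(C)OC(=O)OC(C)(C)C=C
Why: Tsuji–Trost O-allylation in which the phenoxide attacks the more substituted terminus of the π-allyl complex under kinetic control to give the tertiary ether; the two hydroxyls are equivalent, so either gives the same product, and the remaining one is locked in the chelate with the ketone, which should stop the reaction at the mono-ether.

Step 8
Reactants: 11 (2R,3R)-3-[(tert-butyldimethylsilyl)oxy]-1-{2-hydroxy-4-methoxy-6-[(2-methylbut-3-en-2-yl)oxy]phenyl}-2-methylbutan-1-one; 12 3-phenylprop-2-ynal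
Product: 15 (4R)-8-{(2R,3R)-3-[(tert-butyldimethylsilyl)oxy]-2-methylbutanoyl}-5-methoxy-7-[(2-methylbut-3-en-2-yl)oxy]-4-phenyl-3,4-dihydro-2H-chromen-2-one, via cinnamoyl azolium 13 (not isolated), via C-aryl acyl azolium 14 (not isolated)
Conditions: N-mesityl cis-aminoindanol triazolium chloride (10 mol%, the enantiomer that delivers (4R)-15), i-Pr2NEt (10 mol%), toluene, 40 °C
Reagents that add atoms: none
Why: The carbene adds to ynal 12 and an internal redox gives the (E)-cinnamoyl azolium 13; the phenol O–H of 11 adds to its carbonyl and the hemiacetal undergoes a [3,3] shift (Coates–Claisen type, equivalent in outcome to conjugate addition of the ortho carbon) that forms the aryl–benzylic C–C bond and, after proton transfer, acyl azolium 14. The closest known reaction type is the carbene-catalysed enantioselective annulation of ynals or enals with naphthols and other enol-like phenols to 4-aryl-3,4-dihydrocoumarins. The lactone ring closes by 6-exo-trig acyl transfer from the azolium of 14 to the same phenol oxygen, which releases the carbene. The benzylic stereocentre is set under catalyst control, because the aminoindanol backbone blocks one face of the acyl azolium in the ordered [3,3] array and the ring carbon should add to the open face to give, with the chosen catalyst enantiomer, the (R) centre. The step needs site selectivity between the two ring C–H positions and between C- and O-acylation: only the carbon between OH and OMe is ortho to a free hydroxyl, the other hydroxyl is capped as the tertiary allyl ether, and an O-cinnamoyl ester, if formed, is an activated aryl ester that the carbene should return to 13. The (2R,3R) chain makes any minor benzylic epimer a diastereomer, which should be removable by chromatography.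

Step 9
Reactants: 15 (4R)-8-{(2R,3R)-3-[(tert-butyldimethylsilyl)oxy]-2-methylbutanoyl}-5-methoxy-7-[(2-methylbut-3-en-2-yl)oxy]-4-phenyl-3,4-dihydro-2H-chromen-2-one
Product: 17 prop-2-en-1-yl (3R)-3-{2-hydroxy-3-[(2R,3R)-3-hydroxy-2-methylbutanoyl]-6-methoxy-4-[(2-methylbut-3-en-2-yl)oxy]phenyl}-3-phenylpropanoate, via silyl ether allyl ester 16 (not isolated)
Conditions: K2CO3 (0.2 equiv), allyl alcohol, 0 °C to rt; AcOH, concentrate; then TBAF, AcOH (1:1), THF, rt
Reagents that add atoms: allyl alcohol, C=CCO
Why: Base-catalysed alcoholysis of the aryl ester (phenoxide is the better leaving group and the freed phenol gains the hydrogen bond to the ketone) removes the temporary ring, and buffered fluoride then cleaves the TBS ether without enolising the β-hydroxy ketone.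

Step 10
Reactants: 17 prop-2-en-1-yl (3R)-3-{2-hydroxy-3-[(2R,3R)-3-hydroxy-2-methylbutanoyl]-6-methoxy-4-[(2-methylbut-3-en-2-yl)oxy]phenyl}-3-phenylpropanoate
Product: 19 prop-2-en-1-yl (3R)-3-{(2S,3R)-7-methoxy-2,3-dimethyl-5-[(2-methylbut-3-en-2-yl)oxy]-4-oxo-3,4-dihydro-2H-chromen-8-yl}-3-phenylpropanoate, via alkoxyphosphonium phenoxide 18 (not isolated)
Conditions: PPh3, DIAD, THF (dilute), 0 °C to rt
Reagents that add atoms: none
Why: Mitsunobu cycloetherification (6-exo-tet SN2 of the only free phenol on the activated secondary alcohol) with inversion, which turns the (R)-carbinol into the (2S) ring carbon and so gives the cis-2,3-dimethylchroman-4-one from the anti aldol pattern.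

Step 11
Reactants: 19 prop-2-en-1-yl (3R)-3-{(2S,3R)-7-methoxy-2,3-dimethyl-5-[(2-methylbut-3-en-2-yl)oxy]-4-oxo-3,4-dihydro-2H-chromen-8-yl}-3-phenylpropanoate
Product: 21 prop-2-en-1-yl (3R)-3-[(2S,3R)-5-hydroxy-7-methoxy-2,3-dimethyl-6-(3-methylbut-2-en-1-yl)-4-oxo-3,4-dihydro-2H-chromen-8-yl]-3-phenylpropanoate, via ortho-dienone 20 (not isolated)
Conditions: toluene, 110 °C (sealed tube)
Reagents that add atoms: none
Why: Aromatic Claisen rearrangement of the aryl 1,1-dimethylallyl ether, in which C6 is the only ortho carbon that carries hydrogen (C4a is blocked and the para carbon C8 is substituted), so the inverted allyl unit arrives there as the normal prenyl group and dienone 20 tautomerises to the chelated 5-hydroxy arene under neutral conditions.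

Step 12
Reactants: 21 prop-2-en-1-yl (3R)-3-[(2S,3R)-5-hydroxy-7-methoxy-2,3-dimethyl-6-(3-methylbut-2-en-1-yl)-4-oxo-3,4-dihydro-2H-chromen-8-yl]-3-phenylpropanoate
Product: 22 (3R)-3-[(2S,3R)-5-hydroxy-7-methoxy-2,3-dimethyl-6-(3-methylbut-2-en-1-yl)-4-oxo-3,4-dihydro-2H-chromen-8-yl]-3-phenylpropanoic acid
Conditions: Pd(PPh3)4 (5 mol%), morpholine, THF, rt; dilute acid work-up
Reagents that add atoms: none
Why: Palladium(0)-catalysed deallylation (Tsuji–Trost) with morpholine as allyl acceptor frees the acid at room temperature without strong base, so the epimerisable cis chromanone, the prenyl group and the phenol should be untouched.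

**Compound list**
1 | methyl (R)-3-hydroxybutanoate | C[C@@H](O)CC(=O)OC | starting material
2 | dilithium alkoxide-enolate of 1 (dilithium (3R)-1-methoxybut-1-ene-1,3-diolate) | C[C@@H](O[Li])C=C(O[Li])OC | intermediate (not isolated)
3 | methyl (2R,3R)-3-hydroxy-2-methylbutanoate | C[C@@H](O)[C@@H](C)C(=O)OC | intermediate
4 | methyl (2R,3R)-3-[(tert-butyldimethylsilyl)oxy]-2-methylbutanoate | C[C@@H](O[Si](C)(C)C(C)(C)C)[C@@H](C)C(=O)OC | intermediate
5 | (2R,3R)-3-[(tert-butyldimethylsilyl)oxy]-N-methoxy-N,2-dimethylbutanamide | C[C@@H](O[Si](C)(C)C(C)(C)C)[C@@H](C)C(=O)N(C)OC | intermediate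
6 | 5-methoxybenzene-1,3-diol (5-methoxyresorcinol) | COc1cc(O)cc(O)c1 | starting material
7 | 1-methoxy-3,5-bis(methoxymethoxy)benzene | COCOc1cc(OC)cc(OCOC)c1 | intermediate
8 | [4-methoxy-2,6-bis(methoxymethoxy)phenyl]lithium | [Li]c1c(OCOC)cc(OC)cc1OCOC | intermediate (not isolated)
9 | (2R,3R)-3-[(tert-butyldimethylsilyl)oxy]-1-[4-methoxy-2,6-bis(methoxymethoxy)phenyl]-2-methylbutan-1-one | C[C@@H](O[Si](C)(C)C(C)(C)C)[C@@H](C)C(=O)c1c(OCOC)cc(OC)cc1OCOC | intermediate
10 | (2R,3R)-3-[(tert-butyldimethylsilyl)oxy]-1-(2,6-dihydroxy-4-methoxyphenyl)-2-methylbutan-1-one | C[C@@H](O[Si](C)(C)C(C)(C)C)[C@@H](C)C(=O)c1c(O)cc(OC)cc1O | intermediate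
11 | (2R,3R)-3-[(tert-butyldimethylsilyl)oxy]-1-{2-hydroxy-4-methoxy-6-[(2-methylbut-3-en-2-yl)oxy]phenyl}-2-methylbutan-1-one | C[C@@H](O[Si](C)(C)C(C)(C)C)[C@@H](C)C(=O)c1c(O)cc(OC)cc1OC(C)(C)C=C | intermediate
12 | 3-phenylprop-2-ynal | O=CC#Cc1ccccc1 | starting material
13 | (E)-cinnamoyl azolium chloride: cis-fused 2-mesityl indeno-oxazino-triazolium carrying the (E)-3-phenylprop-2-enoyl group on the carbene carbon (the catalyst unit, a single enantiomer, is written without stereodescriptors here and in 14) | O=C(/C=C/c1ccccc1)c1[n+](-c2c(C)cc(C)cc2C)nc2COC3Cc4ccccc4C3n12.[Cl-] | intermediate (not isolated)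
14 | acyl azolium chloride in which the ring carbon ortho to the free OH of 11 is bonded to the (R) β-carbon of the 3-phenylpropanoyl azolium | C[C@@H](O[Si](C)(C)C(C)(C)C)[C@@H](C)C(=O)c1c(O)c([C@H](CC(=O)c2[n+](-c3c(C)cc(C)cc3C)nc3COC4Cc5ccccc5C4n23)c2ccccc2)c(OC)cc1OC(C)(C)C=C.[Cl-] | intermediate (not isolated)
15 | (4R)-8-{(2R,3R)-3-[(tert-butyldimethylsilyl)oxy]-2-methylbutanoyl}-5-methoxy-7-[(2-methylbut-3-en-2-yl)oxy]-4-phenyl-3,4-dihydro-2H-chromen-2-one | C[C@@H](O[Si](C)(C)C(C)(C)C)[C@@H](C)C(=O)c1c2OC(=O)C[C@H](c3ccccc3)c2c(OC)cc1OC(C)(C)C=C | intermediate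
16 | prop-2-en-1-yl (3R)-3-{3-[(2R,3R)-3-[(tert-butyldimethylsilyl)oxy]-2-methylbutanoyl]-2-hydroxy-6-methoxy-4-[(2-methylbut-3-en-2-yl)oxy]phenyl}-3-phenylpropanoate | C[C@@H](O[Si](C)(C)C(C)(C)C)[C@@H](C)C(=O)c1c(O)c([C@H](CC(=O)OCC=C)c2ccccc2)c(OC)cc1OC(C)(C)C=C | intermediate (not isolated)
17 | prop-2-en-1-yl (3R)-3-{2-hydroxy-3-[(2R,3R)-3-hydroxy-2-methylbutanoyl]-6-methoxy-4-[(2-methylbut-3-en-2-yl)oxy]phenyl}-3-phenylpropanoate | C[C@@H](O)[C@@H](C)C(=O)c1c(O)c([C@H](CC(=O)OCC=C)c2ccccc2)c(OC)cc1OC(C)(C)C=C | intermediate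
18 | alkoxyphosphonium phenoxide zwitterion of 17 (Ph3P+ on the side-chain oxygen, phenol deprotonated) | C[C@@H](O[P+](c1ccccc1)(c1ccccc1)c1ccccc1)[C@@H](C)C(=O)c1c([O-])c([C@H](CC(=O)OCC=C)c2ccccc2)c(OC)cc1OC(C)(C)C=C | intermediate (not isolated)
19 | prop-2-en-1-yl (3R)-3-{(2S,3R)-7-methoxy-2,3-dimethyl-5-[(2-methylbut-3-en-2-yl)oxy]-4-oxo-3,4-dihydro-2H-chromen-8-yl}-3-phenylpropanoate | COc1cc(OC(C)(C)C=C)c2c(c1[C@H](CC(=O)OCC=C)c1ccccc1)O[C@@H](C)[C@@H](C)C2=O | intermediate
20 | ortho-dienone tautomer of 21 (C5 ketone, sp3 C6 bearing H and the prenyl group, C7=C8 and C8a=C4a double bonds) | COC1=C([C@H](CC(=O)OCC=C)c2ccccc2)C2=C(C(=O)C1CC=C(C)C)C(=O)[C@H](C)[C@H](C)O2 | intermediate (not isolated)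
21 | prop-2-en-1-yl (3R)-3-[(2S,3R)-5-hydroxy-7-methoxy-2,3-dimethyl-6-(3-methylbut-2-en-1-yl)-4-oxo-3,4-dihydro-2H-chromen-8-yl]-3-phenylpropanoate | COc1c(CC=C(C)C)c(O)c2c(c1[C@H](CC(=O)OCC=C)c1ccccc1)O[C@@H](C)[C@@H](C)C2=O | intermediate
22 | (3R)-3-[(2S,3R)-5-hydroxy-7-methoxy-2,3-dimethyl-6-(3-methylbut-2-en-1-yl)-4-oxo-3,4-dihydro-2H-chromen-8-yl]-3-phenylpropanoic acid | COc1c(CC=C(C)C)c(O)c2c(c1[C@H](CC(=O)O)c1ccccc1)O[C@@H](C)[C@@H](C)C2=O | target

**Summary**
Total step count: 12. Longest linear sequence: 11 steps (1 to 22 through steps 1, 2, 3, 5, 6, 7, 8, 9, 10, 11, 12); the arene branch from 6 joins at step 5.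

Steps most likely to fail:

Step 8. The acyl azolium may be diverted into simple O-acylation of the phenol, or the facial discrimination in the C–C bond formation may be weak because the ring carbon is deactivated by the ortho ketone. Fallback: setting out from 11, the same bond is made by iminium catalysis instead of acyl azolium catalysis. Compound 11 and (E)-cinnamaldehyde, with an α,α-diphenylprolinol trimethylsilyl ether (the enantiomer that gives the 4R adduct) and benzoic acid in CH2Cl2, should undergo Friedel–Crafts alkylation at the same ortho carbon and close to the 2-hydroxychroman (lactol) F1. Oxidation of the lactol F1 with Dess–Martin periodinane and NaHCO3 gives lactone 15, where the route is rejoined.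

Step 10. β-Elimination of the activated alcohol to the enone, followed by unselective conjugate re-addition of the phenol, would scramble C2 and C3. Fallback: setting out from 17, the C–O bond is formed by conjugate addition under catalyst control instead of SN2 displacement. Mesylation (MsCl, Et3N, CH2Cl2, −20 °C) gives the mesylate F2, and E1cB loss of methanesulfonate on warming gives the (E)-2-methylbut-2-enoyl ketone F3, in which the phenol is held in the chelate. Intramolecular oxa-Michael addition of the enone F3 under a cinchona alkaloid (quinine or its pseudo-enantiomer, matched to the 2S,3R series) in chlorobenzene is the reaction type that closes o-(2-methylbut-2-enoyl)phenols to cis-2,3-dimethylchroman-4-ones under kinetic control, and it returns to 19.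

Step 7. The π-allyl complex may alkylate the electron-rich ring carbon or react at its unsubstituted terminus (linear prenyl ether), and a second etherification may follow. Fallback: setting out from 10, copper-catalysed O-propargylation (3-chloro-3-methylbut-1-yne, DBU, CuCl2 cat., MeCN, 0 °C), which forms only the tertiary aryl propargyl ether, gives the propargyl ether F4. Semi-hydrogenation of the propargyl ether F4 over Lindlar catalyst with quinoline returns to 11.

**Further compounds**
F1 | step 8 | (4R)-8-{(2R,3R)-3-[(tert-butyldimethylsilyl)oxy]-2-methylbutanoyl}-5-methoxy-7-[(2-methylbut-3-en-2-yl)oxy]-4-phenyl-3,4-dihydro-2H-chromen-2-ol (anomer mixture) | C[C@@H](O[Si](C)(C)C(C)(C)C)[C@@H](C)C(=O)c1c2OC(O)C[C@H](c3ccccc3)c2c(OC)cc1OC(C)(C)C=C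
F2 | step 10 | prop-2-en-1-yl (3R)-3-{2-hydroxy-6-methoxy-3-[(2R,3R)-2-methyl-3-(methylsulfonyloxy)butanoyl]-4-[(2-methylbut-3-en-2-yl)oxy]phenyl}-3-phenylpropanoate | C[C@@H](OS(C)(=O)=O)[C@@H](C)C(=O)c1c(O)c([C@H](CC(=O)OCC=C)c2ccccc2)c(OC)cc1OC(C)(C)C=C
F3 | step 10 | prop-2-en-1-yl (3R)-3-{2-hydroxy-6-methoxy-3-[(2E)-2-methylbut-2-enoyl]-4-[(2-methylbut-3-en-2-yl)oxy]phenyl}-3-phenylpropanoate | C/C=C(\C)C(=O)c1c(O)c([C@H](CC(=O)OCC=C)c2ccccc2)c(OC)cc1OC(C)(C)C=C
F4 | step 7 | (2R,3R)-3-[(tert-butyldimethylsilyl)oxy]-1-{2-hydroxy-4-methoxy-6-[(2-methylbut-3-yn-2-yl)oxy]phenyl}-2-methylbutan-1-one | C[C@@H](O[Si](C)(C)C(C)(C)C)[C@@H](C)C(=O)c1c(O)cc(OC)cc1OC(C)(C)C#C
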